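**Plan**

1. Numbering (germacrane): ring carbons C1–C10; lactone O–C6, C7, C11(=C13), C12(=O); C14 on C10 (the CHO); C15 on C4 (the CH2OAc). "Ring-cis" means the two ring neighbours of a double bond are cis.
2. Retrosynthesis: C14=O back to C14H3 (allylic oxidation); the C8 ester back to the C8-epimeric alcohol (inversion); then the ring bond C7–C8; then C7=C11 and O–C12 (butenolide), C6–C7, C3–C4, C1–C2 and C10–C14.
3. Enabling feature: the α-methylene-γ-lactone with an oxygen on C8, next to C7, is the retron of an aldehyde allylation. Written as a 3-(bromomethyl)butenolide, C13–C11=C7 is a latent allyl nucleophile whose γ-carbon is ring carbon C7, so the lactone ring can be complete before the carbocycle closes.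
4. Forward: the C8–C3 chain (but-3-yn-1-ol, Me3Al, oxirane) is coupled to a C4–C6/C15 iodoalkene (from a butynediol ether) and vinyl is added at C6. The lactone ring is closed by metathesis, and the ten-membered ring is closed last by intramolecular Nozaki–Hiyama allylation (C7–C8).
5. Stereochemistry: C6 from ligand-controlled divinylzinc addition; C7 and C8 from C6 in the ring closure (trans-lactone, anti carbinol); C8 inverted in the Mitsunobu esterification; acyl centre from (S)-2-methylbutanoic acid. C4=C5 comes from anti-hydroalumination/iodination and a stereoretentive coupling; C1=C10 is made ring-trans and turned ring-cis by the SeO2 ene/[2,3] sequence that also brings in O14.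

Key step: step 14

Remark (assumption): (−)-MIB is taken to direct divinylzinc to the Si face of enal 15, as it does for dialkylzinc additions; should the sense be opposite, (+)-MIB would be used.

**Route**

Step 1
Reactants: 1 but-3-yn-1-ol
Product: 2 1-[(but-3-yn-1-yloxy)methyl]-4-methoxybenzene
Conditions: NaH, 4-methoxybenzyl chloride, Bu4NI (cat.), THF, 0 °C to rt
Reagents that add atoms: 4-methoxybenzyl chloride, COc1ccc(CCl)cc1
Why: Williamson ether synthesis, in which the alkoxide (formed in preference to the acetylide) is benzylated; no stereocentre is involved.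

Step 2
Reactants: 2 1-[(but-3-yn-1-yloxy)methyl]-4-methoxybenzene; 3 oxirane
Product: 6 (3E)-6-[(4-methoxybenzyl)oxy]-4-methylhex-3-en-1-ol, via alkenyldimethylalane 4 (not isolated), via lithium alkenylalanate 5 (not isolated)
Conditions: Me3Al, Cp2ZrCl2 (cat.), CH2Cl2, 0 °C to rt; excess Me3Al removed in vacuo; n-BuLi, THF/hexane, −78 to 0 °C; oxirane, 0 °C to rt; aq. HCl
Reagents that add atoms: trimethylaluminium, C[Al](C)C
Why: Negishi zirconium-catalysed carboalumination adds methyl (C14) and aluminium syn across the terminal alkyne with methyl on the internal carbon C10, and the derived alanate opens oxirane with retention at C1, so C2 should end up cis to the methyl group (ring-trans C1=C10, no stereocentre).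

Step 3
Reactants: 6 (3E)-6-[(4-methoxybenzyl)oxy]-4-methylhex-3-en-1-ol
Product: 7 1-({[(3E)-6-iodo-3-methylhex-3-en-1-yl]oxy}methyl)-4-methoxybenzene
Conditions: I2, PPh3, imidazole, CH2Cl2, 0 °C
Reagents that add atoms: iodine, [I][I]
Why: Appel-type iodination of the primary alcohol by SN2 displacement of the oxyphosphonium ion, which leaves the trisubstituted alkene and the benzyl ether untouched.

Step 4
Reactants: 8 4-[(tert-butyldimethylsilyl)oxy]but-2-yn-1-ol
Product: 10 (2Z)-4-[(tert-butyldimethylsilyl)oxy]-3-iodobut-2-en-1-ol, via cyclic sodium alkenylalanate 9 (not isolated)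
Conditions: NaAlH2(OCH2CH2OMe)2, THF, 0 °C; then I2, −78 to 0 °C
Reagents that add atoms: iodine, [I][I]
Why: Hydroxyl-directed trans-hydroalumination of the propargylic alcohol places aluminium on the distal carbon C4 in a five-membered alanate, and iodinolysis with retention should give the Z-iodide, which fixes C15 trans to C6.

Step 5
Reactants: 7 1-({[(3E)-6-iodo-3-methylhex-3-en-1-yl]oxy}methyl)-4-methoxybenzene; 10 (2Z)-4-[(tert-butyldimethylsilyl)oxy]-3-iodobut-2-en-1-ol
Product: 12 (2E,6E)-3-{[(tert-butyldimethylsilyl)oxy]methyl}-9-[(4-methoxybenzyl)oxy]-7-methylnona-2,6-dien-1-ol, via alkylzinc iodide 11 (not isolated)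
Conditions: 7, Zn dust, LiCl, THF, 40 °C; then 10, Pd(OAc)2 (cat.), SPhos (cat.), THF, rt
Reagents that add atoms: none
Why: Negishi sp3–sp2 cross-coupling of the alkylzinc iodide with the alkenyl iodide under palladium/SPhos catalysis, which tolerates the free hydroxyl and proceeds with retention of the alkene geometry, so C3 ends up cis to C6 (ring-cis C4=C5).

Step 6
Reactants: 12 (2E,6E)-3-{[(tert-butyldimethylsilyl)oxy]methyl}-9-[(4-methoxybenzyl)oxy]-7-methylnona-2,6-dien-1-ol
Product: 13 (2E,6E)-3-{[(tert-butyldimethylsilyl)oxy]methyl}-9-[(4-methoxybenzyl)oxy]-7-methylnona-2,6-dienal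
Conditions: MnO2, CH2Cl2, rt
Reagents that add atoms: none
Why: Chemoselective manganese dioxide oxidation of the primary allylic alcohol to the enal, which should not isomerise the double bond and leaves both ethers alone.

Step 7
Reactants: 13 (2E,6E)-3-{[(tert-butyldimethylsilyl)oxy]methyl}-9-[(4-methoxybenzyl)oxy]-7-methylnona-2,6-dienal
Product: 14 (2E,6E)-3-(hydroxymethyl)-9-[(4-methoxybenzyl)oxy]-7-methylnona-2,6-dienal
Conditions: HF·pyridine, pyridine, THF, 0 °C
Reagents that add atoms: none
Why: Fluoride cleavage of the primary allylic silyl ether under buffered conditions that spare the 4-methoxybenzyl ether; the freed hydroxyl is trans to the formyl group across C4=C5 and so cannot close to a lactol.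

Step 8
Reactants: 14 (2E,6E)-3-(hydroxymethyl)-9-[(4-methoxybenzyl)oxy]-7-methylnona-2,6-dienal
Product: 15 (2E)-2-{(3E)-6-[(4-methoxybenzyl)oxy]-4-methylhex-3-en-1-yl}-4-oxobut-2-en-1-yl acetate
Conditions: Ac2O, pyridine, DMAP (cat.), CH2Cl2, 0 °C
Reagents that add atoms: acetic anhydride, CC(=O)OC(C)=O
Why: Standard acetylation installs the C15 acetate of the target at the one stage where it is the only hydroxyl.

Step 9
Reactants: 15 (2E)-2-{(3E)-6-[(4-methoxybenzyl)oxy]-4-methylhex-3-en-1-yl}-4-oxobut-2-en-1-yl acetate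
Product: 16 (2E,4S)-4-hydroxy-2-{(3E)-6-[(4-methoxybenzyl)oxy]-4-methylhex-3-en-1-yl}hexa-2,5-dien-1-yl acetate
Conditions: (CH2=CH)2Zn [from CH2=CHMgBr and ZnCl2, magnesium salts precipitated with 1,4-dioxane], (−)-MIB (cat.), toluene/hexane, −10 °C
Reagents that add atoms: divinylzinc, C=C[Zn]C=C
Why: Catalytic enantioselective addition of divinylzinc to the aldehyde mediated by the amino alcohol (−)-MIB, in which the zinc aminoalkoxide should deliver vinyl to the Si face and set C6 (S here; the same centre is R once C7 outranks C5), while the organozinc leaves the acetate alone.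

Step 10
Reactants: 16 (2E,4S)-4-hydroxy-2-{(3E)-6-[(4-methoxybenzyl)oxy]-4-methylhex-3-en-1-yl}hexa-2,5-dien-1-yl acetate; 17 2-(bromomethyl)prop-2-enoic acid
Product: 18 (3S,4E)-6-acetoxy-5-{(3E)-6-[(4-methoxybenzyl)oxy]-4-methylhex-3-en-1-yl}hexa-1,4-dien-3-yl 2-(bromomethyl)prop-2-enoate
Conditions: DCC, DMAP (cat.), CH2Cl2, 0 °C
Reagents that add atoms: none
Why: Steglich esterification of the secondary bis-allylic alcohol under neutral conditions, which does not touch the C6 centre.

Step 11
Reactants: 18 (3S,4E)-6-acetoxy-5-{(3E)-6-[(4-methoxybenzyl)oxy]-4-methylhex-3-en-1-yl}hexa-1,4-dien-3-yl 2-(bromomethyl)prop-2-enoate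
Product: 19 (2E)-3-[(2R)-4-(bromomethyl)-5-oxo-2,5-dihydrofuran-2-yl]-2-{(3E)-6-[(4-methoxybenzyl)oxy]-4-methylhex-3-en-1-yl}prop-2-en-1-yl acetate
Conditions: second-generation Hoveyda–Grubbs catalyst (cat.), toluene, 80 °C, high dilution
Reagents that add atoms: none
Why: Ring-closing metathesis between the vinyl group and the 1,1-disubstituted acrylate closes the lactone ring (O–C6–C7=C11–C12) with loss of ethene; the trisubstituted alkenes should not engage, and the phosphine-free catalyst cannot be alkylated by the allylic bromide.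

Step 12
Reactants: 19 (2E)-3-[(2R)-4-(bromomethyl)-5-oxo-2,5-dihydrofuran-2-yl]-2-{(3E)-6-[(4-methoxybenzyl)oxy]-4-methylhex-3-en-1-yl}prop-2-en-1-yl acetate
Product: 20 (2E)-3-[(2R)-4-(bromomethyl)-5-oxo-2,5-dihydrofuran-2-yl]-2-[(3E)-6-hydroxy-4-methylhex-3-en-1-yl]prop-2-en-1-yl acetate
Conditions: DDQ, CH2Cl2/pH 7 buffer, 0 °C to rt
Reagents that add atoms: none
Why: Oxidative cleavage of the 4-methoxybenzyl ether by DDQ (hydride abstraction, then hydrolysis of the oxocarbenium ion) under neutral conditions that should leave the allylic bromide, the acetate and the base-sensitive butenolide intact.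

Step 13
Reactants: 20 (2E)-3-[(2R)-4-(bromomethyl)-5-oxo-2,5-dihydrofuran-2-yl]-2-[(3E)-6-hydroxy-4-methylhex-3-en-1-yl]prop-2-en-1-yl acetate
Product: 21 (2E)-3-[(2R)-4-(bromomethyl)-5-oxo-2,5-dihydrofuran-2-yl]-2-[(3E)-4-methyl-6-oxohex-3-en-1-yl]prop-2-en-1-yl acetate
Conditions: Dess–Martin periodinane, CH2Cl2, 0 °C; used without delay
Reagents that add atoms: none
Why: Dess–Martin oxidation of the primary alcohol gives the β,γ-unsaturated aldehyde under non-basic conditions that should not move the C1=C10 double bond into conjugation.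

Step 14
Reactants: 21 (2E)-3-[(2R)-4-(bromomethyl)-5-oxo-2,5-dihydrofuran-2-yl]-2-[(3E)-4-methyl-6-oxohex-3-en-1-yl]prop-2-en-1-yl acetate
Product: 23 [(3aR,4S,6E,10E,11aR)-4-hydroxy-6-methyl-3-methylidene-2-oxo-2,3,3a,4,5,8,9,11a-octahydrocyclodeca[b]furan-10-yl]methyl acetate (8S alcohol; C1=C10 ring-trans; C4=C5 ring-cis), via allylchromium dichloride 22 (not isolated)
Conditions: CrCl2 (excess), THF, rt, slow addition of 21 to high dilution; aqueous work-up
Reagents that add atoms: none
Why: Two equivalents of divalent chromium (CrCl2) reduce the allylic C13–Br bond to the trivalent allylchromium species 22, whose γ-carbon C7 (the butenolide β-carbon) adds to the chromium-bound C8 aldehyde through a six-membered chair transition state while the double bond moves from C7=C11 to C11=C13. The closest known reaction type is the Nozaki–Hiyama allylation of aldehydes by 2-(bromomethyl)alk-2-enoates, including 3-(bromomethyl)furan-2(5H)-ones, which is also an established way to close ten-membered germacranolide rings. The ten-membered carbocycle closes by 10-exo-trig attack of C7 on the carbonyl carbon C8; the lactone ring is already present and is not opened. C7 is controlled by C6, because the aldehyde can reach only the butenolide face opposite to the C5 substituent, which should give the trans-fused (7R) lactone; C8 is controlled by the chair, in which the ring-locked allyl unit is of the E-crotyl type (C6 trans to C13) and C9 is equatorial, so the anti (8S) carbinol is expected. The step needs γ- rather than α-attack (given by the cyclic transition state), ring closure rather than oligomerisation (high dilution, and the ring-cis C4=C5 bond that turns the chain back towards C7) and addition to the aldehyde only (allylchromium reagents do not attack the acetate or the lactone).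

Step 15
Reactants: 23 [(3aR,4S,6E,10E,11aR)-4-hydroxy-6-methyl-3-methylidene-2-oxo-2,3,3a,4,5,8,9,11a-octahydrocyclodeca[b]furan-10-yl]methyl acetate; 24 (2S)-2-methylbutanoic acid
Product: 25 [(3aR,4R,6E,10E,11aR)-10-(acetoxymethyl)-6-methyl-3-methylidene-2-oxo-2,3,3a,4,5,8,9,11a-octahydrocyclodeca[b]furan-4-yl] (2S)-2-methylbutanoate
Conditions: PPh3, DIAD (betaine pre-formed), toluene, 0 °C to rt
Reagents that add atoms: none
Why: Mitsunobu esterification, in which the C8 alkoxyphosphonium ion is displaced by the carboxylate with SN2 inversion (8S to 8R) while the α-centre of the acid is not involved.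

Step 16
Reactants: 25 [(3aR,4R,6E,10E,11aR)-10-(acetoxymethyl)-6-methyl-3-methylidene-2-oxo-2,3,3a,4,5,8,9,11a-octahydrocyclodeca[b]furan-4-yl] (2S)-2-methylbutanoate
Product: 26 [(3aR,4R,6E,10E,11aR)-10-(acetoxymethyl)-6-(hydroxymethyl)-3-methylidene-2-oxo-2,3,3a,4,5,8,9,11a-octahydrocyclodeca[b]furan-4-yl] (2S)-2-methylbutanoate (C1=C10 now ring-cis; the descriptor stays E because CH2OH outranks C9)
Conditions: SeO2 (cat.), t-BuOOH, CH2Cl2, rt
Reagents that add atoms: selenium dioxide, O=[Se]=O; tert-butyl hydroperoxide, CC(C)(C)OO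
Why: Selenium dioxide allylic oxidation (ene reaction at the electron-rich C1=C10 bond with loss of a C14 hydrogen, then [2,3]-sigmatropic shift of the allylseleninic acid): the sigmatropic step should rebuild the double bond with C14–OH trans to C2, i.e. ring-cis, as is known for 1(10)-trans germacranolides, while the C4=C5 bond is deactivated by its two allylic oxygens.

Step 17
Reactants: 26 [(3aR,4R,6E,10E,11aR)-10-(acetoxymethyl)-6-(hydroxymethyl)-3-methylidene-2-oxo-2,3,3a,4,5,8,9,11a-octahydrocyclodeca[b]furan-4-yl] (2S)-2-methylbutanoate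
Product: 27 [(3aR,4R,6E,10E,11aR)-10-(acetoxymethyl)-6-formyl-3-methylidene-2-oxo-2,3,3a,4,5,8,9,11a-octahydrocyclodeca[b]furan-4-yl] (2S)-2-methylbutanoate
Conditions: MnO2, CH2Cl2, rt
Reagents that add atoms: none
Why: Manganese dioxide oxidation of the only alcohol, a primary allylic one, to the conjugated aldehyde, which is already in its more stable geometry.

**Compound list**

1 | but-3-yn-1-ol | C#CCCO | starting material
2 | 1-[(but-3-yn-1-yloxy)methyl]-4-methoxybenzene | C#CCCOCc1ccc(OC)cc1 | intermediate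
3 | oxirane | C1CO1 | starting material
4 | [(1E)-4-[(4-methoxybenzyl)oxy]-2-methylbut-1-en-1-yl]dimethylalane | COc1ccc(COCC/C(C)=C/[Al](C)C)cc1 | intermediate (not isolated)
5 | lithium butyl[(1E)-4-[(4-methoxybenzyl)oxy]-2-methylbut-1-en-1-yl]dimethylalanate | [Li+].CCCC[Al-](C)(C)/C=C(\C)CCOCc1ccc(OC)cc1 | intermediate (not isolated)
6 | (3E)-6-[(4-methoxybenzyl)oxy]-4-methylhex-3-en-1-ol | OCC/C=C(\C)CCOCc1ccc(OC)cc1 | intermediate
7 | 1-({[(3E)-6-iodo-3-methylhex-3-en-1-yl]oxy}methyl)-4-methoxybenzene | ICC/C=C(\C)CCOCc1ccc(OC)cc1 | intermediate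
8 | 4-[(tert-butyldimethylsilyl)oxy]but-2-yn-1-ol | OCC#CCO[Si](C)(C)C(C)(C)C | starting material
9 | cyclic sodium alkenylalanate (five-membered ring Al–O–C6–C5=C4, two 2-methoxyethoxy groups on Al, CH2OTBS on C4) | [Na+].COCCO[Al-]1(OCCOC)OC/C=C1/CO[Si](C)(C)C(C)(C)C | intermediate (not isolated)
10 | (2Z)-4-[(tert-butyldimethylsilyl)oxy]-3-iodobut-2-en-1-ol | OC/C=C(\I)CO[Si](C)(C)C(C)(C)C | intermediate
11 | [(3E)-6-[(4-methoxybenzyl)oxy]-4-methylhex-3-en-1-yl]zinc iodide | I[Zn]CC/C=C(\C)CCOCc1ccc(OC)cc1 | intermediate (not isolated)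
12 | (2E,6E)-3-{[(tert-butyldimethylsilyl)oxy]methyl}-9-[(4-methoxybenzyl)oxy]-7-methylnona-2,6-dien-1-ol | OC/C=C(/CO[Si](C)(C)C(C)(C)C)CC/C=C(\C)CCOCc1ccc(OC)cc1 | intermediate
13 | (2E,6E)-3-{[(tert-butyldimethylsilyl)oxy]methyl}-9-[(4-methoxybenzyl)oxy]-7-methylnona-2,6-dienal | O=C/C=C(/CO[Si](C)(C)C(C)(C)C)CC/C=C(\C)CCOCc1ccc(OC)cc1 | intermediate
14 | (2E,6E)-3-(hydroxymethyl)-9-[(4-methoxybenzyl)oxy]-7-methylnona-2,6-dienal | O=C/C=C(/CO)CC/C=C(\C)CCOCc1ccc(OC)cc1 | intermediate
15 | (2E)-2-{(3E)-6-[(4-methoxybenzyl)oxy]-4-methylhex-3-en-1-yl}-4-oxobut-2-en-1-yl acetate | O=C/C=C(/COC(C)=O)CC/C=C(\C)CCOCc1ccc(OC)cc1 | intermediate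
16 | (2E,4S)-4-hydroxy-2-{(3E)-6-[(4-methoxybenzyl)oxy]-4-methylhex-3-en-1-yl}hexa-2,5-dien-1-yl acetate | C=C[C@H](O)/C=C(/COC(C)=O)CC/C=C(\C)CCOCc1ccc(OC)cc1 | intermediate
17 | 2-(bromomethyl)prop-2-enoic acid | C=C(CBr)C(=O)O | starting material
18 | (3S,4E)-6-acetoxy-5-{(3E)-6-[(4-methoxybenzyl)oxy]-4-methylhex-3-en-1-yl}hexa-1,4-dien-3-yl 2-(bromomethyl)prop-2-enoate | C=C[C@H](OC(=O)C(=C)CBr)/C=C(/COC(C)=O)CC/C=C(\C)CCOCc1ccc(OC)cc1 | intermediate
19 | (2E)-3-[(2R)-4-(bromomethyl)-5-oxo-2,5-dihydrofuran-2-yl]-2-{(3E)-6-[(4-methoxybenzyl)oxy]-4-methylhex-3-en-1-yl}prop-2-en-1-yl acetate | BrCC1=C[C@@H](/C=C(/COC(C)=O)CC/C=C(\C)CCOCc2ccc(OC)cc2)OC1=O | intermediate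
20 | (2E)-3-[(2R)-4-(bromomethyl)-5-oxo-2,5-dihydrofuran-2-yl]-2-[(3E)-6-hydroxy-4-methylhex-3-en-1-yl]prop-2-en-1-yl acetate | BrCC1=C[C@@H](/C=C(/COC(C)=O)CC/C=C(\C)CCO)OC1=O | intermediate
21 | (2E)-3-[(2R)-4-(bromomethyl)-5-oxo-2,5-dihydrofuran-2-yl]-2-[(3E)-4-methyl-6-oxohex-3-en-1-yl]prop-2-en-1-yl acetate | BrCC1=C[C@@H](/C=C(/COC(C)=O)CC/C=C(\C)CC=O)OC1=O | intermediate
22 | allylchromium dichloride derived from 21 (Cl2Cr on C13, trivalent chromium) | Cl[Cr](Cl)CC1=C[C@@H](/C=C(/COC(C)=O)CC/C=C(\C)CC=O)OC1=O | intermediate (not isolated)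
23 | [(3aR,4S,6E,10E,11aR)-4-hydroxy-6-methyl-3-methylidene-2-oxo-2,3,3a,4,5,8,9,11a-octahydrocyclodeca[b]furan-10-yl]methyl acetate | C=C1C(=O)O[C@@H]2/C=C(/COC(C)=O)CC/C=C(\C)C[C@H](O)[C@@H]12 | intermediate
24 | (2S)-2-methylbutanoic acid | CC[C@H](C)C(=O)O | starting material
25 | [(3aR,4R,6E,10E,11aR)-10-(acetoxymethyl)-6-methyl-3-methylidene-2-oxo-2,3,3a,4,5,8,9,11a-octahydrocyclodeca[b]furan-4-yl] (2S)-2-methylbutanoate | C=C1C(=O)O[C@@H]2/C=C(/COC(C)=O)CC/C=C(\C)C[C@@H](OC(=O)[C@@H](C)CC)[C@@H]12 | intermediate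
26 | [(3aR,4R,6E,10E,11aR)-10-(acetoxymethyl)-6-(hydroxymethyl)-3-methylidene-2-oxo-2,3,3a,4,5,8,9,11a-octahydrocyclodeca[b]furan-4-yl] (2S)-2-methylbutanoate | C=C1C(=O)O[C@@H]2/C=C(/COC(C)=O)CC/C=C(/CO)C[C@@H](OC(=O)[C@@H](C)CC)[C@@H]12 | intermediate
27 | [(3aR,4R,6E,10E,11aR)-10-(acetoxymethyl)-6-formyl-3-methylidene-2-oxo-2,3,3a,4,5,8,9,11a-octahydrocyclodeca[b]furan-4-yl] (2S)-2-methylbutanoate | C=C1C(=O)O[C@@H]2/C=C(/COC(C)=O)CC/C=C(/C=O)C[C@@H](OC(=O)[C@@H](C)CC)[C@@H]12 | target

**Count and risks**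

Total steps: 17. Longest linear sequence: 16 (steps 1–3 and 5–17, from but-3-yn-1-ol; step 4 makes the side fragment).

The three steps most likely to fail:

Step 14. What may go wrong: intermolecular coupling or simple reduction of the allylic bromide may outrun closure of the ten-membered ring, because the nucleophile is generated while the substrate is still being added. Fallback: separate the making of the nucleophile from the ring closure by using an isolable allylboronate. Setting out from 20, palladium-catalysed borylation of the allylic bromide (B2pin2, Pd2(dba)3) would give the 3-(pinacolborylmethyl)butenolide alcohol F1, and Dess–Martin oxidation would give the boronate aldehyde F2. Heating F2 at high dilution in toluene (Sc(OTf)3 if needed) should close the ring by intramolecular allylboration of the 2-alkoxycarbonyl-allylboronate type, through the same chair and with the same anti outcome. Aqueous work-up brings the route back at 23.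

Step 16. What may go wrong: the sigmatropic step may keep the 1(10) double bond ring-trans, wholly or in part, because the ring and not the acyclic preference may decide its geometry. Fallback: move the control of this geometry from the kinetic oxidation to a thermodynamic equilibration of the enal. Setting out from 25, the same oxidation would then give the ring-trans allylic alcohol F3, and MnO2 would give the ring-trans enal F4. Catalytic iodine in CH2Cl2 under visible light (reversible addition of an iodine atom to the enal) should then isomerise F4 to the more stable ring-cis enal, which is 27.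

Step 15. What may go wrong: the hindered C8 alkoxyphosphonium ion may eliminate towards C9 to give a conjugated diene, or the weakly acidic aliphatic acid may fail to displace it. Fallback: a two-stage inversion through a sulfonate. Setting out from 23, chloromethanesulfonyl chloride and pyridine would give the chloromethanesulfonate F5. Caesium (S)-2-methylbutanoate (from 24 and Cs2CO3) with 18-crown-6 in toluene should displace it with inversion and bring the route back at 25.

Further compounds
F1 | step 14 | (2E)-2-[(3E)-6-hydroxy-4-methylhex-3-en-1-yl]-3-{(2R)-5-oxo-4-[(4,4,5,5-tetramethyl-1,3,2-dioxaborolan-2-yl)methyl]-2,5-dihydrofuran-2-yl}prop-2-en-1-yl acetate | CC1(C)OB(CC2=C[C@@H](/C=C(/COC(C)=O)CC/C=C(\C)CCO)OC2=O)OC1(C)C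
F2 | step 14 | (2E)-2-[(3E)-4-methyl-6-oxohex-3-en-1-yl]-3-{(2R)-5-oxo-4-[(4,4,5,5-tetramethyl-1,3,2-dioxaborolan-2-yl)methyl]-2,5-dihydrofuran-2-yl}prop-2-en-1-yl acetate | CC1(C)OB(CC2=C[C@@H](/C=C(/COC(C)=O)CC/C=C(\C)CC=O)OC2=O)OC1(C)C
F3 | step 16 | [(3aR,4R,6Z,10E,11aR)-10-(acetoxymethyl)-6-(hydroxymethyl)-3-methylidene-2-oxo-2,3,3a,4,5,8,9,11a-octahydrocyclodeca[b]furan-4-yl] (2S)-2-methylbutanoate | C=C1C(=O)O[C@@H]2/C=C(/COC(C)=O)CC/C=C(\CO)C[C@@H](OC(=O)[C@@H](C)CC)[C@@H]12
F4 | step 16 | [(3aR,4R,6Z,10E,11aR)-10-(acetoxymethyl)-6-formyl-3-methylidene-2-oxo-2,3,3a,4,5,8,9,11a-octahydrocyclodeca[b]furan-4-yl] (2S)-2-methylbutanoate | C=C1C(=O)O[C@@H]2/C=C(/COC(C)=O)CC/C=C(\C=O)C[C@@H](OC(=O)[C@@H](C)CC)[C@@H]12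
F5 | step 15 | chloromethanesulfonate of 23 (C8–OSO2CH2Cl; C6, C7 and C8 arranged as in 23) | C=C1C(=O)O[C@@H]2/C=C(/COC(C)=O)CC/C=C(\C)C[C@H](OS(=O)(=O)CCl)[C@@H]12
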